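Readings and results are calculated for substances that don't exist, and the scatter is random.

3 questions lie before us: which flask ends with the higher excess of right-handed substrate over left-handed substrate, and how high each excess stands.

| flask | left-handed substrate | right-handed substrate | partner | racemization catalyst | precatalyst | remark | time |
|---|---|---|---|---|---|---|---|
| north-east | 0.15 M | 0.15 M | 0.36 M | 75 µM | 6.6 mM | run made earlier |  |
| west | 0.15 M | 0.15 M | 0.51 M | 75 µM | 6.6 mM | run made earlier |  |
| Saturday's | 0.15 M | 0.15 M | 0.450 M | 75 µM | 6.6 mM |  | 3.0 min |
| Sunday's | 0.15 M | 0.15 M | 0.250 M | 75 µM | 6.6 mM |  | 3.0 min |

- north-east (time / s: right-handed substrate / %, left-handed substrate / %, left-handed product / %): 10.0: 49.7, 49.6, 2.5; 25.0: 49.1, 42.8, 5.7; 40.0: 48.6, 36.1, 14.2; 60.0: 45.8, 26.6, 23.9; 90.0: 42.3, 21.4, 36.8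
- west (time / s: right-handed substrate / %, left-handed substrate / %, left-handed product / %): 20.0: 48.7, 41.9, 7.5; 40.0: 47.5, 26.9, 23.4; 50.0: 47.4, 22.1, 27.9; 80.0: 40.6, 13.1, 45.0; 90.0: 38.0, 11.2, 50.5

(readings scatter by 1 percentage point)

- free catalyst is single-handed; left-handed substrate and right-handed substrate are mirror images of each other, charged as a racemate, each of them at the stated concentration
- on the list of suspects stand: partner + free catalyst + left-handed substrate -> free catalyst + left-handed product; partner + free catalyst + right-handed substrate -> free catalyst + right-handed product; left-handed substrate + racemization catalyst <-> right-handed substrate + racemization catalyst; partner + precatalyst -> free catalyst + spent reagent; 2 partner -> self-condensation product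
- an excess is the difference of the two amounts in percent of their sum
- an excess is below zero if the other one leads

- which one finishes higher in excess of right-handed substrate over left-handed substrate among what is left of the two ("neither" within 2 percentage points) (Saturday's / Sunday's / neither)
- excess of right-handed substrate over left-handed substrate among what is left of the two at the end, Saturday's
- excess of right-handed substrate over left-handed substrate among what is left of the two at the end, Sunday's

What does the flask do? Free catalyst and partner turn left-handed substrate into left-handed product. In the west run right-handed substrate fell to 38.0% by 90.0 s, yet the three columns still sum to 99.7%. So I read the racemization catalyst as feeding right-handed substrate over into left-handed substrate.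

What end must each flask reach? Each turn of substrate costs one partner, so I take the partner budget, the partner charged as a fraction of both substrates charged 0.833. That figure is Sunday's budget; Saturday's is 1.50. Sunday's budget falls short of one, so there partner is the limiting reagent, and at least 16.7% of the charge must stay substrate, drifting towards zero excess. Saturday's budget exceeds one, so the budget sets no such floor there.

But the question stops at 3.0 min, so how fast is the approach? At 90.0 s the excess reads 32.8% in the north-east run and 54.5% in the west run. A straight line in partner gives 45.8% for Saturday's and 16.9% for Sunday's at that time.

Is that line safe for Sunday's? Less so, since its partner of 0.250 M lies below the 0.36 M of the north-east run. Still, the gap of 29 percentage points on the line at 90.0 s far exceeds the margin. I commit to Saturday's first, each flask somewhat above its line by 3.0 min.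

The forecast named Saturday's, with 47% and 25%, and said of Sunday's: “Partner runs low here, so racemization erodes the excess”.

The flasks give 58.6% for Saturday's and 28.7% for Sunday's.

    partner + free catalyst + left-handed substrate → free catalyst + left-handed product (k = 104 L² mol⁻² s⁻¹)
    partner + free catalyst + right-handed substrate → free catalyst + right-handed product (k = 1.56 L² mol⁻² s⁻¹)
    left-handed substrate + racemization catalyst ⇌ right-handed substrate + racemization catalyst, rate k3*[racemization catalyst]*[left-handed substrate] forward; the back reaction follows from the equilibrium constant (k = 82.5 L mol⁻¹ s⁻¹)
    partner + precatalyst → free catalyst + spent reagent (k = 0.00604 L mol⁻¹ s⁻¹)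
    2 partner → self-condensation product (k = 0.00436 L mol⁻¹ s⁻¹)

At 3.00 min Sunday's partner is worth 24.5% of the charge against 55.1% of substrate. By 30.0 min, with partner at 0%, Sunday's flask, on its budget of 0.833, holds 31.8% as substrate, above the floor, at an excess of 0%. The neighbour of Saturday's charged with 0.11 M of partner has a budget of 0.367 and reads an excess of 9.21%.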